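**Retrosynthetic overview**

- The target is a 6-oxabicyclo[3.2.1]octane-7,8-dione: ring A is the furan-2,4-dione (C1, C7, O6, C5, C8) and ring B the carbocycle (C1, C2, C3, C4, C5, C8). C2 is the only CH2 of ring B, so the C2–C3 bond is cut to a primary C2 radical on ring A and an enal β-carbon C3 hanging from C4.
- The C3 prenyl group comes last, by Wittig reaction of a C3 acetaldehyde arm; ring B comes from 6-exo decarboxylative radical closure of the N-acyloxyphthalimide of the C1 acetic acid arm.
- C1 is set by Tsuji–Trost prenylation of the tetronate anti to the C4 chain; ring A comes from one-pot O-succinylation and Lacey–Dieckmann closure of a tertiary α-hydroxy β-keto ester.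
- C5 is set by carbenoid O–H insertion, Claisen shift and α-ketol shift with chirality transfer from an (S)-allylic alcohol made from (R)-glyceraldehyde acetonide.
- Ring order: ring A (step 6), then ring B (step 11).

Key step: step 11

Assumption: the sense of chirality transfer in step 5 is derived from a chair Claisen transition state of the (Z)-enol and a syn-periplanar α-ketol shift, which map (S)-7 onto (R)-10; if the sense proves opposite, the antipodal glyceraldehyde acetonide is used instead.

**Step 1**
Reactants: 1 methyl 4-methyl-3-oxopentanoate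
Product: 2 methyl 2-diazo-4-methyl-3-oxopentanoate
Conditions: 4-acetamidobenzenesulfonyl azide, Et3N, MeCN, 0 °C → rt
Reagents that add atoms: 4-acetamidobenzenesulfonyl azide, CC(=O)Nc1ccc(cc1)S(=O)(=O)N=[N+]=[N-]
Why: Regitz diazo transfer to the doubly activated methylene of a β-keto ester is standard and leaves both carbonyl groups untouched.

**Step 2**
Reactants: 3 (R)-2,2-dimethyl-1,3-dioxolane-4-carbaldehyde; 4 isopropyltriphenylphosphonium iodide
Product: 5 (S)-2,2-dimethyl-4-(2-methylprop-1-en-1-yl)-1,3-dioxolane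
Conditions: 4, KN(SiMe3)2, THF, 0 °C; then 3, −78 °C → rt
Reagents that add atoms: none
Why: Wittig olefination with the non-stabilised isopropylidene ylide gives the trisubstituted alkene, and addition at low temperature keeps the α-alkoxy stereocentre intact (the descriptor changes to S only through the priority switch).

**Step 3**
Reactants: 5 (S)-2,2-dimethyl-4-(2-methylprop-1-en-1-yl)-1,3-dioxolane
Product: 6 (S)-4-methylpent-3-ene-1,2-diol
Conditions: AcOH/H2O (4:1), rt
Reagents that add atoms: none
Why: Mild aqueous acid hydrolyses the isopropylidene acetal at the acetal carbon without ionising the allylic C–O bond, so the carbinol configuration is kept.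

**Step 4**
Reactants: 6 (S)-4-methylpent-3-ene-1,2-diol
Product: 7 (S)-1-[(tert-butyldiphenylsilyl)oxy]-4-methylpent-3-en-2-ol
Conditions: TBDPSCl, imidazole, CH2Cl2, 0 °C
Reagents that add atoms: tert-butyldiphenylsilyl chloride, CC(C)(C)[Si](Cl)(c1ccccc1)c1ccccc1
Why: The bulky silyl chloride silylates the primary hydroxyl selectively over the secondary allylic one, and the resulting ether is robust enough for BF3, strong base and the acidic tetronic acid later on.

**Step 5**
Reactants: 2 methyl 2-diazo-4-methyl-3-oxopentanoate; 7 (S)-1-[(tert-butyldiphenylsilyl)oxy]-4-methylpent-3-en-2-ol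
Product: 10 methyl (R,E)-6-[(tert-butyldiphenylsilyl)oxy]-2-hydroxy-3,3-dimethyl-2-(2-methylpropanoyl)hex-4-enoate, via (Z)-enol ether 8 (not isolated), via tertiary carbinol keto ester 9 (not isolated)
Conditions: Rh2(OAc)4 (1 mol %), PhH, 80 °C, slow addition of 2 to 7; then BF3·OEt2, rt
Reagents that add atoms: none
Why: The dirhodium carbenoid inserts into the O–H bond to give (Z)-enol ether 8, whose chair Claisen shift (silyloxymethyl group equatorial, enforced by allylic strain against the cis methyl group) should outrun tautomerisation and carry the carbinol configuration to the tertiary carbinol of 9, and the BF3-promoted α-ketol rearrangement then moves the tertiary allylic carbon suprafacially to the neighbouring ketone carbon, fixing C5 as (R).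

**Step 6**
Reactants: 10 methyl (R,E)-6-[(tert-butyldiphenylsilyl)oxy]-2-hydroxy-3,3-dimethyl-2-(2-methylpropanoyl)hex-4-enoate; 11 succinic anhydride
Product: 13 2-{(S)-5-[(E)-5-[(tert-butyldiphenylsilyl)oxy]-2-methylpent-3-en-2-yl]-4-hydroxy-5-(2-methylpropanoyl)-2-oxo-2,5-dihydrofuran-3-yl}acetic acid, via hemisuccinate 12 (not isolated)
Conditions: LiN(SiMe3)2 (1.05 equiv), THF, −78 °C; 11, −78 → 0 °C; LiN(SiMe3)2 (2.3 equiv), −78 °C → rt; aq. HCl work-up
Reagents that add atoms: none
Why: The lithium alkoxide of the tertiary alcohol opens the anhydride to hemisuccinate carboxylate 12, and the ester enolate then formed at C1 (the CH2 beside the carboxylate is not deprotonated) attacks the methyl ester carbon C8 in a 5-exo-trig Lacey–Dieckmann condensation driven by tetronate formation, while C5 carries no hydrogen and keeps its configuration.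

**Step 7**
Reactants: 13 the tetronic acid of step 6; 14 3-methylbut-2-en-1-yl acetate (prenyl acetate)
Product: 15 2-{(3R,5R)-5-[(E)-5-[(tert-butyldiphenylsilyl)oxy]-2-methylpent-3-en-2-yl]-3-(3-methylbut-2-en-1-yl)-5-(2-methylpropanoyl)-2,4-dioxooxolan-3-yl}acetic acid
Conditions: Pd(PPh3)4 (5 mol %), Et3N, THF, 45 °C
Reagents that add atoms: none
Why: In this Tsuji–Trost allylation the soft tetronate carbon C1 attacks the unsubstituted terminus of the (1,1-dimethylallyl)palladium complex, O-allyl and carboxylate-allyl products re-ionise so that C-alkylation is the sink, and the electrophile should enter anti to the bulky tert-alkyl C4 group on C5, placing prenyl cis to the isobutyryl group and the acetic acid arm cis to the C4 chain.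

**Step 8**
Reactants: 15 the silyl ether acid of step 7
Product: 16 2-{(3R,5R)-5-[(E)-5-hydroxy-2-methylpent-3-en-2-yl]-3-(3-methylbut-2-en-1-yl)-5-(2-methylpropanoyl)-2,4-dioxooxolan-3-yl}acetic acid
Conditions: HF·pyridine, pyridine, THF, 0 °C → rt
Reagents that add atoms: none
Why: Buffered HF cleaves the primary silyl ether under acidic, non-nucleophilic conditions that spare the base-sensitive non-enolisable tricarbonyl unit and the trisubstituted alkene.

**Step 9**
Reactants: 16 the hydroxy acid of step 8
Product: 17 2-{(3R,5R)-3-(3-methylbut-2-en-1-yl)-5-[(E)-2-methyl-5-oxopent-3-en-2-yl]-5-(2-methylpropanoyl)-2,4-dioxooxolan-3-yl}acetic acid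
Conditions: Dess–Martin periodinane, CH2Cl2, 0 °C → rt
Reagents that add atoms: none
Why: Dess–Martin oxidation converts the primary allylic alcohol into the (E)-enal under neutral conditions that tolerate the free carboxylic acid and the alkenes.

**Step 10**
Reactants: 17 the enal acid of step 9; 18 N-hydroxyphthalimide
Product: 19 1,3-dioxoisoindolin-2-yl 2-{(3R,5R)-3-(3-methylbut-2-en-1-yl)-5-[(E)-2-methyl-5-oxopent-3-en-2-yl]-5-(2-methylpropanoyl)-2,4-dioxooxolan-3-yl}acetate
Conditions: N,N'-diisopropylcarbodiimide, DMAP (cat.), CH2Cl2, 0 °C → rt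
Reagents that add atoms: none
Why: Steglich-type carbodiimide coupling gives the redox-active ester under neutral conditions, and the enal β-carbon, shielded by the adjacent quaternary C4, should not take up the weakly nucleophilic N-hydroxyphthalimide.

**Step 11**
Reactants: 19 the N-acyloxyphthalimide of step 10
Product: 22 2-[(1R,3S,5R)-4,4-dimethyl-1-(3-methylbut-2-en-1-yl)-5-(2-methylpropanoyl)-7,8-dioxo-6-oxabicyclo[3.2.1]octan-3-yl]acetaldehyde, via primary C2 radical 20 (not isolated), via cyclised α-formyl radical 21 (not isolated)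
Conditions: Ru(bpy)3Cl2·6H2O (2 mol %), Hantzsch ester (diethyl 2,6-dimethyl-1,4-dihydropyridine-3,5-dicarboxylate, 1.5 equiv), degassed MeCN/CH2Cl2, 5 mM, blue LEDs, 0 °C
Reagents that add atoms: none
Why: The photoreduced catalyst [Ru(bpy)3]+ transfers one electron to the N-acyloxyphthalimide, which fragments to phthalimide anion, CO2 and the primary C2 radical 20; this nucleophilic radical adds to the electron-poor β-carbon C3 of the enal and the α-formyl radical 21 takes a hydrogen atom from the Hantzsch ester, the closest known reaction type being the reductive decarboxylative Giese cyclization of redox-active esters. Ring B (C1, C2, C3, C4, C5, C8) closes in the 6-exo-trig mode, the 7-endo alternative at the α-carbon being polarity-mismatched. C3 is set by the substrate: in the chair-like transition state the enal arm is equatorial, on the face away from the O6–C7 bridge, because the axial site points into that bridge, and the ends at C1 and C5 are already cis on ring A. The step needs the closure to outrun a Dowd–Beckwith-type 1,2-acyl shift of the C2 radical onto the C8 carbonyl and direct hydrogen-atom transfer to C2. The cis-locked ends, the gem-dimethyl group at C4, the electron-poor acceptor, high dilution of the hydrogen donor and irradiation at 0 °C (the conjugate addition should have the lower activation enthalpy) should secure this.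

**Step 12**
Reactants: 22 the bicyclic aldehyde of step 11; 4 isopropyltriphenylphosphonium iodide
Product: 23 (1R,3R,5R)-4,4-dimethyl-1,3-bis(3-methylbut-2-en-1-yl)-5-(2-methylpropanoyl)-6-oxabicyclo[3.2.1]octane-7,8-dione (CNP0231965.1)
Conditions: 4, KN(SiMe3)2, THF, 0 °C; ylide added slowly to 22, THF, −78 → 0 °C
Reagents that add atoms: none
Why: Wittig olefination with the non-stabilised isopropylidene ylide should be far faster at the unhindered aldehyde than at the two ketones (each flanked by a quaternary carbon) or the lactone, inverse addition at −78 °C keeps excess basic ylide away from the tricarbonyl unit, and no stereocentre is touched.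

**Compound list**

1 | methyl 4-methyl-3-oxopentanoate | CC(C)C(=O)CC(=O)OC | starting material
2 | methyl 2-diazo-4-methyl-3-oxopentanoate | CC(C)C(=O)C(=[N+]=[N-])C(=O)OC | intermediate
3 | (R)-2,2-dimethyl-1,3-dioxolane-4-carbaldehyde | O=C[C@H]1COC(C)(C)O1 | starting material
4 | isopropyltriphenylphosphonium iodide | CC(C)[P+](c1ccccc1)(c1ccccc1)c1ccccc1.[I-] | starting material
5 | (S)-2,2-dimethyl-4-(2-methylprop-1-en-1-yl)-1,3-dioxolane | CC(C)=C[C@H]1COC(C)(C)O1 | intermediate
6 | (S)-4-methylpent-3-ene-1,2-diol | CC(C)=C[C@H](O)CO | intermediate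
7 | (S)-1-[(tert-butyldiphenylsilyl)oxy]-4-methylpent-3-en-2-ol | CC(C)=C[C@H](O)CO[Si](c1ccccc1)(c1ccccc1)C(C)(C)C | intermediate
8 | methyl (Z)-2-{[(S)-1-[(tert-butyldiphenylsilyl)oxy]-4-methylpent-3-en-2-yl]oxy}-3-hydroxy-4-methylpent-2-enoate | COC(=O)/C(O[C@H](CO[Si](c1ccccc1)(c1ccccc1)C(C)(C)C)C=C(C)C)=C(/O)C(C)C | intermediate (not isolated)
9 | methyl (S,E)-7-[(tert-butyldiphenylsilyl)oxy]-3-hydroxy-4,4-dimethyl-2-oxo-3-(propan-2-yl)hept-5-enoate | COC(=O)C(=O)[C@](O)(C(C)C)C(C)(C)/C=C/CO[Si](c1ccccc1)(c1ccccc1)C(C)(C)C | intermediate (not isolated)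
10 | methyl (R,E)-6-[(tert-butyldiphenylsilyl)oxy]-2-hydroxy-3,3-dimethyl-2-(2-methylpropanoyl)hex-4-enoate | CC(C)C(=O)[C@@](O)(C(=O)OC)C(C)(C)/C=C/CO[Si](c1ccccc1)(c1ccccc1)C(C)(C)C | intermediate
11 | succinic anhydride | O=C1CCC(=O)O1 | starting material
12 | 4-{[(R,E)-6-[(tert-butyldiphenylsilyl)oxy]-1-methoxy-3,3-dimethyl-2-(2-methylpropanoyl)-1-oxohex-4-en-2-yl]oxy}-4-oxobutanoic acid (hemisuccinate of 10, present as its lithium salt) | CC(C)C(=O)[C@@](OC(=O)CCC(=O)O)(C(=O)OC)C(C)(C)/C=C/CO[Si](c1ccccc1)(c1ccccc1)C(C)(C)C | intermediate (not isolated)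
13 | 2-{(S)-5-[(E)-5-[(tert-butyldiphenylsilyl)oxy]-2-methylpent-3-en-2-yl]-4-hydroxy-5-(2-methylpropanoyl)-2-oxo-2,5-dihydrofuran-3-yl}acetic acid | OC(=O)CC1=C(O)[C@@](C(=O)C(C)C)(OC1=O)C(C)(C)/C=C/CO[Si](c2ccccc2)(c2ccccc2)C(C)(C)C | intermediate
14 | 3-methylbut-2-en-1-yl acetate | CC(C)=CCOC(C)=O | starting material
15 | 2-{(3R,5R)-5-[(E)-5-[(tert-butyldiphenylsilyl)oxy]-2-methylpent-3-en-2-yl]-3-(3-methylbut-2-en-1-yl)-5-(2-methylpropanoyl)-2,4-dioxooxolan-3-yl}acetic acid (acetic acid arm cis to the C4 chain) | OC(=O)C[C@@]1(CC=C(C)C)C(=O)O[C@](C(=O)C(C)C)(C1=O)C(C)(C)/C=C/CO[Si](c2ccccc2)(c2ccccc2)C(C)(C)C | intermediate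
16 | 2-{(3R,5R)-5-[(E)-5-hydroxy-2-methylpent-3-en-2-yl]-3-(3-methylbut-2-en-1-yl)-5-(2-methylpropanoyl)-2,4-dioxooxolan-3-yl}acetic acid | OC(=O)C[C@@]1(CC=C(C)C)C(=O)O[C@](C(=O)C(C)C)(C1=O)C(C)(C)/C=C/CO | intermediate
17 | 2-{(3R,5R)-3-(3-methylbut-2-en-1-yl)-5-[(E)-2-methyl-5-oxopent-3-en-2-yl]-5-(2-methylpropanoyl)-2,4-dioxooxolan-3-yl}acetic acid | OC(=O)C[C@@]1(CC=C(C)C)C(=O)O[C@](C(=O)C(C)C)(C1=O)C(C)(C)/C=C/C=O | intermediate
18 | N-hydroxyphthalimide | ON1C(=O)c2ccccc2C1=O | starting material
19 | 1,3-dioxoisoindolin-2-yl ester of 17 (key-step precursor) | O=C(C[C@@]1(CC=C(C)C)C(=O)O[C@](C(=O)C(C)C)(C1=O)C(C)(C)/C=C/C=O)ON1C(=O)c2ccccc2C1=O | intermediate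
20 | primary C2 radical from 19 (CH2 radical on C1 of ring A) | [CH2][C@@]1(CC=C(C)C)C(=O)O[C@](C(=O)C(C)C)(C1=O)C(C)(C)/C=C/C=O | intermediate (not isolated)
21 | cyclised α-formyl radical (radical on the carbon between C3 and CHO) | O=C[CH][C@@H]1C[C@@]2(CC=C(C)C)C(=O)O[C@](C(=O)C(C)C)(C2=O)C1(C)C | intermediate (not isolated)
22 | 2-[(1R,3S,5R)-4,4-dimethyl-1-(3-methylbut-2-en-1-yl)-5-(2-methylpropanoyl)-7,8-dioxo-6-oxabicyclo[3.2.1]octan-3-yl]acetaldehyde | O=CC[C@@H]1C[C@@]2(CC=C(C)C)C(=O)O[C@](C(=O)C(C)C)(C2=O)C1(C)C | intermediate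
23 | (1R,3R,5R)-4,4-dimethyl-1,3-bis(3-methylbut-2-en-1-yl)-5-(2-methylpropanoyl)-6-oxabicyclo[3.2.1]octane-7,8-dione | CC(C)=CC[C@@H]1C[C@@]2(CC=C(C)C)C(=O)O[C@](C(=O)C(C)C)(C2=O)C1(C)C | target

**Step count**

Total: 12 steps. Longest linear sequence: 11 steps (3 → 23, steps 2–12).

**Steps most likely to fail**

1. Step 11. The C2 radical may attack the C8 carbonyl beside it (1,2-acyl shift with enlargement of ring A) or be reduced before it reaches C3. Fallback: the C8 carbonyl is taken out for the duration of the radical step. Setting out from 15, NaBH(OAc)3 in MeCN/AcOH, with hydride delivered from boron bound to the carboxylate arm, should reduce C8 alone and place the hydroxyl trans to that arm (so no γ-lactone can form), giving the C8 carbinol F1. HF·pyridine then gives the diol acid F2, and TEMPO/PhI(OAc)2 oxidises only the primary allylic alcohol to the enal carbinol acid F3. N-Hydroxyphthalimide 18 and N,N'-diisopropylcarbodiimide give the redox-active ester F4, and the photoreductive closure under the conditions of step 11 gives the bicyclic hydroxy aldehyde F5. Dess–Martin oxidation of the C8 carbinol returns to 22.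

2. Step 5. Tautomerisation of enol 8 to the keto ether may outrun the congested Claisen shift between two fully substituted carbons, or the α-ketol shift may lose stereochemical fidelity. Fallback: 2 and 7 are joined with Rh2(OAc)4 in CH2Cl2 at rt and the enol is left to tautomerise to the α-alkoxy β-keto ester F6. This is rearranged by an anionic [2,3]-Wittig shift (1,5,7-triazabicyclo[4.4.0]dec-5-ene, cat., toluene, 50 °C) through an envelope transition state with the silyloxymethyl group exo, which gives 10 directly. The configuration delivered at C5 would be checked before going on.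

3. Step 7. The prenyl electrophile may enter on the wrong face of the tetronate (syn to the C4 chain) or stay on oxygen. Fallback: if the syn face is preferred, the order of the two C1 substituents is inverted. Setting out from 10, the lithium alkoxide is acylated with 5-methylhex-4-enoyl chloride to the ester F7, and LiN(SiMe3)2 effects the Dieckmann closure to the 3-prenyl tetronic acid F8. C-Alkylation with allyl iodoacetate (Cs2CO3, DMF) then brings in the acetic acid arm on the preferred face to give the allyl ester F9, and Pd(PPh3)4/PhSiH3 removes the allyl group to return to 15.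

**Further compounds**

F1 | step 11 | C8 carbinol of 15 (4-hydroxy-2-oxooxolane, hydroxyl cis to the prenyl group, C1 and C5 as in 15) | OC(=O)C[C@@]1(CC=C(C)C)C(=O)O[C@](C(=O)C(C)C)([C@@H]1O)C(C)(C)/C=C/CO[Si](c2ccccc2)(c2ccccc2)C(C)(C)C
F2 | step 11 | desilylated diol acid from F1 | OC(=O)C[C@@]1(CC=C(C)C)C(=O)O[C@](C(=O)C(C)C)([C@@H]1O)C(C)(C)/C=C/CO
F3 | step 11 | (E)-enal C8 carbinol acid from F2 | OC(=O)C[C@@]1(CC=C(C)C)C(=O)O[C@](C(=O)C(C)C)([C@@H]1O)C(C)(C)/C=C/C=O
F4 | step 11 | 1,3-dioxoisoindolin-2-yl ester of F3 | O=C(C[C@@]1(CC=C(C)C)C(=O)O[C@](C(=O)C(C)C)([C@@H]1O)C(C)(C)/C=C/C=O)ON1C(=O)c2ccccc2C1=O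
F5 | step 11 | 8-hydroxy analogue of 22 (bicyclic hydroxy aldehyde) | O=CC[C@@H]1C[C@@]2(CC=C(C)C)C(=O)O[C@](C(=O)C(C)C)([C@@H]2O)C1(C)C
F6 | step 5 | methyl 2-{[(S)-1-[(tert-butyldiphenylsilyl)oxy]-4-methylpent-3-en-2-yl]oxy}-4-methyl-3-oxopentanoate (both epimers at C2) | COC(=O)C(O[C@H](CO[Si](c1ccccc1)(c1ccccc1)C(C)(C)C)C=C(C)C)C(=O)C(C)C
F7 | step 7 | 5-methylhex-4-enoate ester of the tertiary alcohol 10 | CC(C)C(=O)[C@@](OC(=O)CCC=C(C)C)(C(=O)OC)C(C)(C)/C=C/CO[Si](c1ccccc1)(c1ccccc1)C(C)(C)C
F8 | step 7 | (S)-5-[(E)-5-[(tert-butyldiphenylsilyl)oxy]-2-methylpent-3-en-2-yl]-4-hydroxy-3-(3-methylbut-2-en-1-yl)-5-(2-methylpropanoyl)furan-2(5H)-one | CC(C)=CCC1=C(O)[C@@](C(=O)C(C)C)(OC1=O)C(C)(C)/C=C/CO[Si](c2ccccc2)(c2ccccc2)C(C)(C)C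
F9 | step 7 | allyl ester of 15 | C=CCOC(=O)C[C@@]1(CC=C(C)C)C(=O)O[C@](C(=O)C(C)C)(C1=O)C(C)(C)/C=C/CO[Si](c2ccccc2)(c2ccccc2)C(C)(C)C
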